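The route rests on cutting the pendant 3,4-dimethoxyphenyl ring (C1'–C6') off C1 and replacing it by an ethynyl group. In the target, C1 of the dihydronaphthalene carries two nearly identical dimethoxyaryl rings, the fused benzo ring (C4a–C8a) and the pendant one; as an aryl/ethynyl carbon it becomes a propargylic centre that asymmetric copper catalysis can set. The key step then grows the whole pendant arene in one operation: cobalt-catalysed [4+2] cycloaddition of the alkyne with 2,3-dimethoxybuta-1,3-diene and dehydrogenation, two C–C bonds and one ring. Its precursor is the (4R)-β-ethynyl methyl ketone carrying the 2-bromo-4,5-dimethoxyphenyl group, whose bromide later closes the carbocycle by enolate arylation, where C2 is set trans.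

Key step: step 4

Remark on the chemistry (1): the carbon α to the ketone (later C2 of the target) is deliberately left uncontrolled until step 5. The acyclic ketones formed in steps 3 and 4 are therefore epimer pairs at that carbon, with the propargylic/diaryl carbon fixed as R; their names and SMILES show the 3S epimer.

Remark on the chemistry (2): the sense of induction of the copper catalyst in step 3 is an assumption. The ligand enantiomer that gives 4R is identified in a first run, and the mirror-image ligand is used if required.

Step 1
Reactants: 1 2-bromo-4,5-dimethoxybenzaldehyde; 2 ethynylmagnesium bromide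
Product: 4 rac-1-(2-bromo-4,5-dimethoxyphenyl)prop-2-yn-1-yl acetate, via bromomagnesium propargylic alkoxide 3 (not isolated)
Conditions: 2 (0.5 M in THF, 1.2 equiv), THF, 0 °C; then Ac2O (1.5 equiv), 0 °C → rt
Reagents that add atoms: acetic anhydride, CC(=O)OC(C)=O
Why: Grignard 1,2-addition of the alkynyl nucleophile to the aldehyde and O-acetylation of the magnesium alkoxide in the same flask should give the propargylic acetate directly; the carbinol centre is left racemic on purpose because step 3 passes through a planar copper allenylidene and sets it afresh.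

Step 2
Reactants: 5 ethyl 2-methyl-3-oxobutanoate
Product: 7 2-methyl-3-oxobutanoic acid, via sodium 2-methyl-3-oxobutanoate 6 (not isolated)
Conditions: NaOH (1 M aq, 1.1 equiv), 0 °C → rt; then 1 M HCl to pH 2, 0 °C, Et2O extraction, concentrated cold and used at once
Reagents that add atoms: sodium hydroxide, [Na+].[OH-]
Why: Cold saponification (ester hydrolysis) should give the β-keto acid, which decarboxylates only slowly below room temperature and is used immediately; its stereocentre is irrelevant because it is lost in step 3.

Step 3
Reactants: 4 rac-1-(2-bromo-4,5-dimethoxyphenyl)prop-2-yn-1-yl acetate; 7 2-methyl-3-oxobutanoic acid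
Product: 8 (3S,4R)-4-(2-bromo-4,5-dimethoxyphenyl)-3-methylhex-5-yn-2-one
Conditions: 7 (1.5 equiv), Cu(MeCN)4BF4 (5 mol%), enantiopure tridentate P,N,N ligand (phosphine–ketimine–pyridine type, 5.5 mol%), iPr2NEt (2.5 equiv), MeOH, 0 °C, argon
Reagents that add atoms: none
Why: Copper-catalysed enantioselective decarboxylative propargylic alkylation: the copper acetylide of 4 expels acetate to give a copper allenylidene, the enol(ate) of 7 attacks its γ-carbon on the face left open by the chiral ligand, which sets C4 as R, and loss of CO2 unmasks the methyl ketone, C3 being formed by uncontrolled protonation (see remark 1).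

Step 4
Reactants: 8 (3S,4R)-4-(2-bromo-4,5-dimethoxyphenyl)-3-methylhex-5-yn-2-one; 9 2,3-dimethoxybuta-1,3-diene
Product: 11 (3S,4R)-4-(2-bromo-4,5-dimethoxyphenyl)-4-(3,4-dimethoxyphenyl)-3-methylbutan-2-one, via 1,4-cyclohexadiene bis(enol ether) 10 (not isolated)
Conditions: CoBr2(dppe) (10 mol%), Zn (20 mol%), ZnI2 (20 mol%), 9 (2 equiv), CH2Cl2, rt; filtration through basic alumina; then DDQ (1.05 equiv), CH2Cl2, 0 °C
Reagents that add atoms: none
Why: Zinc reduces CoBr2(dppe) and ZnI2 abstracts halide to give a cobalt(I) species that binds the terminal alkyne and the s-cis diene, couples them oxidatively to a cobaltacycle and reductively eliminates the 1,4-cyclohexadiene 10, joining each alkyne carbon to one diene terminus; DDQ then removes the two doubly allylic hydrogens to aromatise. The closest known reaction type is the neutral cobalt-catalysed Diels–Alder reaction of non-activated terminal alkynes with 2,3-disubstituted or 2-siloxy butadienes, followed by DDQ oxidation of the dihydroarene. The new ring is a six-membered carbocycle closed by intermolecular [4+2] annulation (both bonds in one catalytic cycle, no tether) and then converted into the benzene ring by dehydrogenation. No stereocentre is formed; C4 is a spectator because the cycle is non-basic and never touches the C4–H bond, and C3 need not survive. The step needs chemoselectivity for the alkyne over the aryl bromide and the ketone, which the cobalt–diphosphine catalyst in CH2Cl2 at room temperature should provide because it engages only the two π-partners, and no regiochemical choice arises because the diene is C2-symmetric, so either orientation gives the same 3,4-dimethoxyphenyl ring. DDQ is held at about one equivalent at 0 °C so that the fast aromatisation of the bis(enol ether) is finished before the doubly benzylic C–H of 11 can be attacked.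

Step 5
Reactants: 11 (3S,4R)-4-(2-bromo-4,5-dimethoxyphenyl)-4-(3,4-dimethoxyphenyl)-3-methylbutan-2-one
Product: 13 (3S,4R)-4-(3,4-dimethoxyphenyl)-6,7-dimethoxy-3-methyl-3,4-dihydronaphthalen-2(1H)-one, via cis-(3R,4R)-tetralone 12 (not isolated)
Conditions: Pd2(dba)3 (2.5 mol%), XPhos (6 mol%), NaOtBu (2.5 equiv), toluene (0.03 M), 80 °C; aq. NH4Cl; then TsOH·H2O (0.2 equiv), degassed toluene, 60 °C
Reagents that add atoms: none
Why: Intramolecular palladium-catalysed ketone α-arylation (enolate arylation): only the methyl-side enolate can reach the aryl–palladium bond to close a six-membered ring (the internal enolate would give a four-membered ring), and the acid-catalysed keto–enol equilibration that follows should set C3 (C2 of the target) under thermodynamic control trans to the C4 aryl group, so that neither substituent must be axial, while C4 is not enolisable and keeps the configuration from step 3.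

Step 6
Reactants: 13 (3S,4R)-4-(3,4-dimethoxyphenyl)-6,7-dimethoxy-3-methyl-3,4-dihydronaphthalen-2(1H)-one
Product: 15 (3S,4R)-4-(3,4-dimethoxyphenyl)-6,7-dimethoxy-3-methyl-3,4-dihydronaphthalen-2-yl trifluoromethanesulfonate, via potassium enolate 14 (not isolated)
Conditions: KHMDS (1.1 equiv), THF, −78 °C; then PhNTf2 (1.2 equiv), −78 → 0 °C
Reagents that add atoms: N-phenylbis(trifluoromethanesulfonimide), O=S(=O)(N(c1ccccc1)S(=O)(=O)C(F)(F)F)C(F)(F)F
Why: Regioselective enolate O-triflation: the benzylic C1 protons are far more acidic and less hindered than the tertiary C3–H because their enolate is conjugated to the arene, so the enol triflate should form toward C1 only and the C3 stereocentre set in step 5 is not touched.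

Step 7
Reactants: 15 (3S,4R)-4-(3,4-dimethoxyphenyl)-6,7-dimethoxy-3-methyl-3,4-dihydronaphthalen-2-yl trifluoromethanesulfonate
Product: 16 (1R,2S)-1-(3,4-dimethoxyphenyl)-6,7-dimethoxy-2,3-dimethyl-1,2-dihydronaphthalene
Conditions: MeZnCl (2 equiv), Pd(dppf)Cl2 (5 mol%), THF, rt → 50 °C
Reagents that add atoms: methylzinc chloride, C[Zn]Cl
Why: Negishi cross-coupling of the enol triflate with a methylzinc reagent (oxidative addition, transmetalation, reductive elimination; methyl has no β-hydrogen) should install the C3 methyl group under neutral conditions that leave the allylic C2–H and the doubly benzylic C1–H, and hence both stereocentres, untouched.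

Compound list
1 | 2-bromo-4,5-dimethoxybenzaldehyde | COc1cc(Br)c(C=O)cc1OC | starting material
2 | ethynylmagnesium bromide | C#C[Mg]Br | starting material
3 | bromomagnesium 1-(2-bromo-4,5-dimethoxyphenyl)prop-2-yn-1-olate (racemic, not isolated) | C#CC(O[Mg]Br)c1cc(OC)c(OC)cc1Br | intermediate
4 | rac-1-(2-bromo-4,5-dimethoxyphenyl)prop-2-yn-1-yl acetate | CC(=O)OC(C#C)c1cc(OC)c(OC)cc1Br | intermediate
5 | ethyl 2-methyl-3-oxobutanoate (racemic) | CCOC(=O)C(C)C(C)=O | starting material
6 | sodium 2-methyl-3-oxobutanoate (not isolated) | CC(=O)C(C)C(=O)[O-].[Na+] | intermediate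
7 | 2-methyl-3-oxobutanoic acid (racemic) | CC(=O)C(C)C(=O)O | intermediate
8 | (3S,4R)-4-(2-bromo-4,5-dimethoxyphenyl)-3-methylhex-5-yn-2-one (3S epimer shown; 3R epimer also present) | CC(=O)[C@@H](C)[C@H](C#C)c1cc(OC)c(OC)cc1Br | intermediate
9 | 2,3-dimethoxybuta-1,3-diene | C=C(OC)C(OC)=C | starting material
10 | (3S,4R)-4-(2-bromo-4,5-dimethoxyphenyl)-4-(4,5-dimethoxycyclohexa-1,4-dien-1-yl)-3-methylbutan-2-one (not isolated; 3S epimer shown; 3R epimer also present) | CC(=O)[C@@H](C)[C@H](C1=CCC(OC)=C(OC)C1)c1cc(OC)c(OC)cc1Br | intermediate
11 | (3S,4R)-4-(2-bromo-4,5-dimethoxyphenyl)-4-(3,4-dimethoxyphenyl)-3-methylbutan-2-one (3S epimer shown; 3R epimer also present) | CC(=O)[C@@H](C)[C@H](c1ccc(OC)c(OC)c1)c1cc(OC)c(OC)cc1Br | intermediate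
12 | (3R,4R)-4-(3,4-dimethoxyphenyl)-6,7-dimethoxy-3-methyl-3,4-dihydronaphthalen-2(1H)-one (cis, not isolated) | COc1ccc([C@@H]2c3cc(OC)c(OC)cc3CC(=O)[C@@H]2C)cc1OC | intermediate
13 | (3S,4R)-4-(3,4-dimethoxyphenyl)-6,7-dimethoxy-3-methyl-3,4-dihydronaphthalen-2(1H)-one (trans) | COc1ccc([C@@H]2c3cc(OC)c(OC)cc3CC(=O)[C@H]2C)cc1OC | intermediate
14 | potassium (3S,4R)-4-(3,4-dimethoxyphenyl)-6,7-dimethoxy-3-methyl-3,4-dihydronaphthalen-2-olate (not isolated) | COc1ccc([C@@H]2c3cc(OC)c(OC)cc3C=C([O-])[C@H]2C)cc1OC.[K+] | intermediate
15 | (3S,4R)-4-(3,4-dimethoxyphenyl)-6,7-dimethoxy-3-methyl-3,4-dihydronaphthalen-2-yl trifluoromethanesulfonate | COc1ccc([C@@H]2c3cc(OC)c(OC)cc3C=C(OS(=O)(=O)C(F)(F)F)[C@H]2C)cc1OC | intermediate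
16 | (1R,2S)-1-(3,4-dimethoxyphenyl)-6,7-dimethoxy-2,3-dimethyl-1,2-dihydronaphthalene (trans) | COc1ccc([C@@H]2c3cc(OC)c(OC)cc3C=C(C)[C@H]2C)cc1OC | target

Total step count: 7.
Longest linear sequence: 6 steps (1 → 4 → 8 → 11 → 13 → 15 → 16); step 2 is a one-step side branch.

Steps most likely to fail

Step 4. The low-valent cobalt may insert into the C–Br bond instead of binding the alkyne. Zinc iodide may hydrolyse or oligomerise the electron-rich diene, or trigger oxygen-to-alkyne cycloisomerisation of the alkynyl ketone. DDQ may over-oxidise the doubly benzylic position. The fallback gives up the latent arene and brings the pendant ring in ready-made by asymmetric conjugate arylation, setting out from 1 and coming back at 11. Horner–Wadsworth–Emmons olefination of 1 with diethyl [2-(methoxy(methyl)amino)-2-oxoethyl]phosphonate (NaH, THF) should give (E)-3-(2-bromo-4,5-dimethoxyphenyl)-N-methoxy-N-methylprop-2-enamide F1. Rhodium/chiral diene-catalysed 1,4-addition of (3,4-dimethoxyphenyl)boronic acid (aqueous dioxane, KOH; ligand antipode chosen for 3R) should give (3R)-3-(2-bromo-4,5-dimethoxyphenyl)-3-(3,4-dimethoxyphenyl)-N-methoxy-N-methylpropanamide F2. Enolate methylation (LDA, MeI, THF, −78 °C) should give (3R)-3-(2-bromo-4,5-dimethoxyphenyl)-3-(3,4-dimethoxyphenyl)-N-methoxy-N,2-dimethylpropanamide F3 as its C2 epimers. MeMgBr (THF, 0 °C) then converts the N-methoxy-N-methylamide into ketone 11, again as the C3 epimer pair that step 5 converges.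

Step 3. The branched β-keto acid may be too slow to attack the hindered γ-carbon of the allenylidene, so that decarboxylation to butanone and poor facial discrimination at copper take over. The fallback moves the controlling element from copper to an amine catalyst and secures the propargylic centre by separating diastereomers; it sets out from 4 and comes back at 8. Cooperative copper/secondary-amine catalysis with propanal is used: CuOTf·½C6H6, rac-BINAP, the (R)-configured diarylprolinol trimethylsilyl ether, toluene, 0 °C. The enamine face should fix the α-carbon as S (by the usual shielding model) in (2S)-3-(2-bromo-4,5-dimethoxyphenyl)-2-methylpent-4-ynal F4, formed as both propargylic epimers. MeMgBr (THF, −78 °C) should give (3S)-4-(2-bromo-4,5-dimethoxyphenyl)-3-methylhex-5-yn-2-ol F5. Dess–Martin oxidation should give 8 together with (3S,4S)-4-(2-bromo-4,5-dimethoxyphenyl)-3-methylhex-5-yn-2-one F6. The two are diastereomers and are separated by chromatography, so 8 is reached as the (3S,4R) isomer however well copper differentiates the allenylidene faces.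

Step 5. Oxidative addition into the electron-rich, ortho-branched aryl bromide may be slow. Base-driven processes could then compete: aldol condensation of the methyl ketone, O-arylation of the enolate, and intermolecular arylation or air oxidation of the tetralone enolate. The acid equilibration may also stop at a modest trans preference. The fallback separates enolate generation from the coupling; it sets out from 11 and comes back at 13. Kinetic deprotonation at the methyl group and silylation (LDA, TMSCl, THF, −78 °C) should give {[(4R)-4-(2-bromo-4,5-dimethoxyphenyl)-4-(3,4-dimethoxyphenyl)-3-methylbut-1-en-2-yl]oxy}trimethylsilane F7. Fluoride-promoted palladium-catalysed arylation of the silyl enol ether (Bu3SnF, Pd(OAc)2/P(t-Bu)3, toluene, 80 °C) closes the tetralone through a tin enolate without free base. The same acid equilibration leads to 13; any remaining cis isomer is removed by chromatography and resubmitted to the equilibration.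

Further compounds
F1 | step 4 | (E)-3-(2-bromo-4,5-dimethoxyphenyl)-N-methoxy-N-methylprop-2-enamide | CON(C)C(=O)/C=C/c1cc(OC)c(OC)cc1Br
F2 | step 4 | (3R)-3-(2-bromo-4,5-dimethoxyphenyl)-3-(3,4-dimethoxyphenyl)-N-methoxy-N-methylpropanamide | CON(C)C(=O)C[C@H](c1ccc(OC)c(OC)c1)c1cc(OC)c(OC)cc1Br
F3 | step 4 | (3R)-3-(2-bromo-4,5-dimethoxyphenyl)-3-(3,4-dimethoxyphenyl)-N-methoxy-N,2-dimethylpropanamide (C2 epimer pair, C2 left open) | CON(C)C(=O)C(C)[C@H](c1ccc(OC)c(OC)c1)c1cc(OC)c(OC)cc1Br
F4 | step 3 | (2S)-3-(2-bromo-4,5-dimethoxyphenyl)-2-methylpent-4-ynal (C3 epimer pair, C3 left open) | O=C[C@@H](C)C(C#C)c1cc(OC)c(OC)cc1Br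
F5 | step 3 | (3S)-4-(2-bromo-4,5-dimethoxyphenyl)-3-methylhex-5-yn-2-ol (C2 and C4 left open) | CC(O)[C@@H](C)C(C#C)c1cc(OC)c(OC)cc1Br
F6 | step 3 | (3S,4S)-4-(2-bromo-4,5-dimethoxyphenyl)-3-methylhex-5-yn-2-one | CC(=O)[C@@H](C)[C@@H](C#C)c1cc(OC)c(OC)cc1Br
F7 | step 5 | {[(4R)-4-(2-bromo-4,5-dimethoxyphenyl)-4-(3,4-dimethoxyphenyl)-3-methylbut-1-en-2-yl]oxy}trimethylsilane (C3 epimer pair, C3 left open) | C=C(O[Si](C)(C)C)C(C)[C@H](c1ccc(OC)c(OC)c1)c1cc(OC)c(OC)cc1Br
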